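**Plan**
- Retrosynthesis: after removal of two MOM acetals, ring C is cut in one stroke at C2–C3 and at O1–C8a. This gives a ring B aldehyde (brings C2 and O1) and a ring A 2-fluoroaryl methyl ketone, used as its enol silane (brings C3, C4 and C8a).
- Enabling feature: the C4 ketone sits on C4a, ortho to C8a, so O1–C8a=C4a–C4=O is a benzo-fused vinylogous ester. The same carbonyl makes C3 an enolate carbon and makes C8a–F an SNAr site; the enol silane is a 1-fluoro-3-silyloxy diene whose C4a=C8a bond is hidden in ring A.
- Forward, ring A fragment: 4-bromo-3-fluorophenol → MOM ether → metalation between F and OMOM with prenylation → Br/Li exchange and acetylation → enol silane. Ring B fragment: 3-bromo-4-hydroxybenzaldehyde → MOM ether → Stille prenylation.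
- The fragments are joined and ring C is closed in one flask: catalytic enantioselective Mukaiyama aldol addition (C2–C3), then fluoride-relayed desilylative SNAr (O1–C8a). Mild acid then frees the two phenols.
- Stereochemistry: the only stereocentre, C2, is set by a chiral boron Lewis acid in the aldol event (Si-face attack on the aldehyde). The ring closure leaves the C2–O bond intact, so it is carried unchanged to (2S).

Key step: step 7

Assumption: the sense of induction of the boron catalyst is taken over from the parent pair benzaldehyde / 1-phenyl-1-(trimethylsilyloxy)ethene; should the substituted pair answer with the opposite sense, the catalyst from (S)-tryptophan is used and nothing else changes.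

**Route**

Step 1
Reactants: 1 4-bromo-3-fluorophenol
Product: 2 1-bromo-2-fluoro-4-(methoxymethoxy)benzene
Conditions: MeOCH2Cl, i-Pr2NEt, CH2Cl2, 0 → 25 °C
Reagents that add atoms: chloromethyl methyl ether, COCCl
Why: Williamson-type O-alkylation of the phenol by the reactive α-chloro ether under amine base; the MOM acetal is chosen because it directs the later metalation and withstands organolithium reagents, the boron Lewis acid and fluoride.

Step 2
Reactants: 2 1-bromo-2-fluoro-4-(methoxymethoxy)benzene
Product: 5 1-bromo-2-fluoro-4-(methoxymethoxy)-3-(3-methylbut-2-en-1-yl)benzene, via aryllithium 3 (not isolated), via arylcopper 4 (not isolated)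
Conditions: i-Pr2NLi, THF, −78 °C; CuBr·SMe2, −78 °C; 1-bromo-3-methylbut-2-ene, −78 → 0 °C
Reagents that add atoms: 1-bromo-3-methylbut-2-ene (prenyl bromide), CC(C)=CCBr
Why: Directed ortho-metalation: the hydrogen flanked by fluorine and the MOM ether is by far the most acidic, i-Pr2NLi removes it without bromine–lithium exchange, and transmetalation to copper stops loss of LiF and steers the allylation to the primary carbon of the bromide (SN2), which should give the linear prenyl group.

Step 3
Reactants: 5 1-bromo-2-fluoro-4-(methoxymethoxy)-3-(3-methylbut-2-en-1-yl)benzene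
Product: 7 1-[2-fluoro-4-(methoxymethoxy)-3-(3-methylbut-2-en-1-yl)phenyl]ethan-1-one, via aryllithium 6 (not isolated)
Conditions: n-BuLi, THF, −78 °C; N-methoxy-N-methylacetamide, −78 → 0 °C; sat. aq. NH4Cl
Reagents that add atoms: N-methoxy-N-methylacetamide, CC(=O)N(C)OC
Why: Bromine–lithium exchange at −78 °C is faster than any deprotonation and the ortho-fluoro aryllithium is stable at this temperature, and acylation with the Weinreb amide stops at the ketone (Weinreb ketone synthesis).

Step 4
Reactants: 7 1-[2-fluoro-4-(methoxymethoxy)-3-(3-methylbut-2-en-1-yl)phenyl]ethan-1-one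
Product: 9 {1-[2-fluoro-4-(methoxymethoxy)-3-(3-methylbut-2-en-1-yl)phenyl]ethenyloxy}trimethylsilane, via lithium enolate 8 (not isolated)
Conditions: i-Pr2NLi, THF, −78 °C; Me3SiCl, −78 → 0 °C; pentane, filtration under argon (no aqueous work-up)
Reagents that add atoms: chlorotrimethylsilane, C[Si](C)(C)Cl
Why: Kinetic enolisation at the only enolisable position (the methyl group) and O-silylation of the lithium enolate by the hard silyl chloride should give the enol silane, which is used at once.

Step 5
Reactants: 10 3-bromo-4-hydroxybenzaldehyde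
Product: 11 3-bromo-4-(methoxymethoxy)benzaldehyde
Conditions: MeOCH2Cl, i-Pr2NEt, CH2Cl2, 0 → 25 °C
Reagents that add atoms: chloromethyl methyl ether, COCCl
Why: Williamson-type O-alkylation as in step 1; the aldehyde is inert to these conditions.

Step 6
Reactants: 11 3-bromo-4-(methoxymethoxy)benzaldehyde
Product: 12 4-(methoxymethoxy)-3-(3-methylbut-2-en-1-yl)benzaldehyde
Conditions: tributyl(3-methylbut-2-en-1-yl)stannane, Pd(PPh3)4 (5 mol%), DMF, 90 °C
Reagents that add atoms: tributyl(3-methylbut-2-en-1-yl)stannane, CCCC[Sn](CCCC)(CCCC)CC=C(C)C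
Why: Stille coupling: zerovalent palladium inserts into the C–Br bond, the aldehyde and the acetal are tolerated, and reductive elimination at the unsubstituted terminus of the prenyl ligand should give the linear 3-methylbut-2-enyl arene.

Step 7
Reactants: 9 {1-[2-fluoro-4-(methoxymethoxy)-3-(3-methylbut-2-en-1-yl)phenyl]ethenyloxy}trimethylsilane; 12 4-(methoxymethoxy)-3-(3-methylbut-2-en-1-yl)benzaldehyde
Product: 14 (2S)-7-(methoxymethoxy)-2-[4-(methoxymethoxy)-3-(3-methylbut-2-en-1-yl)phenyl]-8-(3-methylbut-2-en-1-yl)-2,3-dihydro-4H-chromen-4-one, via silyl ether 13 (not isolated)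
Conditions: 12 (1.0 equiv), 9 (1.1 equiv), (4R)-2-butyl-4-(1H-indol-3-ylmethyl)-3-(4-methylphenylsulfonyl)-1,3,2-oxazaborolidin-5-one (20 mol%, made from N-tosyl-(R)-tryptophan and n-BuB(OH)2), EtCN, −78 °C; then n-Bu4N[Ph3SiF2] (30 mol%), DMF, −40 → 25 °C; pH 7 buffer
Reagents that add atoms: none
Why: Proposed new method: the boron Lewis acid binds the aldehyde of 12 and enol silane 9 adds through an open transition state (C2–C3), silyl transfer to the aldolate oxygen frees the catalyst and leaves silyl ether 13; catalytic fluoride then unmasks the C2 alkoxide, which adds to C8a of the ortho-fluoroaryl ketone (Meisenheimer adduct, charge held by the C4 carbonyl) and expels fluoride (O1–C8a), and this fluoride desilylates the next molecule of 13, so that the closure runs as a chain with Me3SiF as the only co-product and without stoichiometric base. The closest known reaction types are the oxazaborolidinone-catalysed Mukaiyama aldol addition of aryl methyl ketone enol silanes to aromatic aldehydes, the aldol-then-cyclisation pathway of the hetero-Diels–Alder reaction of 1-alkoxy-3-silyloxybutadienes with aldehydes, and fluoride-catalysed SNAr of silyl ethers on carbonyl-activated aryl fluorides; new is their union in one flask on a diene whose terminal double bond is an arene bond. Ring C closes by addition–elimination at C8a, formally a 6-endo-trig conjugate addition of the alkoxide to the C8a=C4a–C4=O vinylogous acyl fluoride followed by loss of fluoride and return of aromaticity to ring A. The C2 stereocentre is set in the aldol event by the catalyst, whose indole ring covers one face of the bound aldehyde so that 9 attacks the Si face, and it is retained because the SNAr breaks no bond at C2. The step needs facial selectivity (catalyst control, with 12 as the limiting partner so that no aldehyde is left for a racemic fluoride-catalysed aldol) and closure faster than retro-aldol or E1cB loss of the oxygen substituent, which the ortho placing of the acyl group and the fluorine on ring A (a 6-membered closure onto an activated carbon) and the low standing concentration of alkoxide should secure. Chemoselectivity is otherwise fixed by the substrates: the methyl group of 9 is the only enolisable position, 12 cannot enolise, and C8a is the only carbon that bears a leaving group.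

Step 8
Reactants: 14 (2S)-7-(methoxymethoxy)-2-[4-(methoxymethoxy)-3-(3-methylbut-2-en-1-yl)phenyl]-8-(3-methylbut-2-en-1-yl)-2,3-dihydro-4H-chromen-4-one
Product: 15 glabrol (2S)-7-hydroxy-2-[4-hydroxy-3-(3-methylbut-2-en-1-yl)phenyl]-8-(3-methylbut-2-en-1-yl)-2,3-dihydro-4H-chromen-4-one
Conditions: HCl (1 M in MeOH), 25 °C, stopped at full conversion
Reagents that add atoms: none
Why: Acid-catalysed transacetalisation of the two aryl MOM acetals to dimethoxymethane, conditions in common use for prenylated flavanones; dilute acid at room temperature should neither open ring C (racemisation of flavanones runs through base-induced E1cB opening) nor add the freed phenols to the prenyl double bonds.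

**Compound list**
1 | 4-bromo-3-fluorophenol | Oc1ccc(Br)c(F)c1 | starting material
2 | 1-bromo-2-fluoro-4-(methoxymethoxy)benzene | COCOc1ccc(Br)c(F)c1 | intermediate
3 | [3-bromo-2-fluoro-6-(methoxymethoxy)phenyl]lithium | [Li]c1c(OCOC)ccc(Br)c1F | intermediate
4 | [3-bromo-2-fluoro-6-(methoxymethoxy)phenyl]copper | [Cu]c1c(OCOC)ccc(Br)c1F | intermediate
5 | 1-bromo-2-fluoro-4-(methoxymethoxy)-3-(3-methylbut-2-en-1-yl)benzene | COCOc1ccc(Br)c(F)c1CC=C(C)C | intermediate
6 | [2-fluoro-4-(methoxymethoxy)-3-(3-methylbut-2-en-1-yl)phenyl]lithium | [Li]c1ccc(OCOC)c(CC=C(C)C)c1F | intermediate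
7 | 1-[2-fluoro-4-(methoxymethoxy)-3-(3-methylbut-2-en-1-yl)phenyl]ethan-1-one | CC(=O)c1ccc(OCOC)c(CC=C(C)C)c1F | intermediate
8 | lithium 1-[2-fluoro-4-(methoxymethoxy)-3-(3-methylbut-2-en-1-yl)phenyl]ethen-1-olate | [Li]OC(=C)c1ccc(OCOC)c(CC=C(C)C)c1F | intermediate
9 | {1-[2-fluoro-4-(methoxymethoxy)-3-(3-methylbut-2-en-1-yl)phenyl]ethenyloxy}trimethylsilane | C=C(O[Si](C)(C)C)c1ccc(OCOC)c(CC=C(C)C)c1F | intermediate
10 | 3-bromo-4-hydroxybenzaldehyde | O=Cc1ccc(O)c(Br)c1 | starting material
11 | 3-bromo-4-(methoxymethoxy)benzaldehyde | COCOc1ccc(C=O)cc1Br | intermediate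
12 | 4-(methoxymethoxy)-3-(3-methylbut-2-en-1-yl)benzaldehyde | COCOc1ccc(C=O)cc1CC=C(C)C | intermediate
13 | (3S)-1-[2-fluoro-4-(methoxymethoxy)-3-(3-methylbut-2-en-1-yl)phenyl]-3-[4-(methoxymethoxy)-3-(3-methylbut-2-en-1-yl)phenyl]-3-(trimethylsilyloxy)propan-1-one | CC(C)=CCc1cc([C@@H](O[Si](C)(C)C)CC(=O)c2ccc(OCOC)c(CC=C(C)C)c2F)ccc1OCOC | intermediate
14 | (2S)-7-(methoxymethoxy)-2-[4-(methoxymethoxy)-3-(3-methylbut-2-en-1-yl)phenyl]-8-(3-methylbut-2-en-1-yl)-2,3-dihydro-4H-chromen-4-one | CC(C)=CCc1cc([C@@H]2CC(=O)c3ccc(OCOC)c(CC=C(C)C)c3O2)ccc1OCOC | intermediate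
15 | glabrol (2S)-7-hydroxy-2-[4-hydroxy-3-(3-methylbut-2-en-1-yl)phenyl]-8-(3-methylbut-2-en-1-yl)-2,3-dihydro-4H-chromen-4-one | CC(C)=CCc1cc([C@@H]2CC(=O)c3ccc(O)c(CC=C(C)C)c3O2)ccc1O | target

**Count**
Total steps: 8. Longest linear sequence: 6 (steps 1, 2, 3, 4, 7, 8).

**Steps most likely to fail**

Step 7 (bears the new-method label). Once fluoride has unmasked the aldolate, retro-aldol cleavage with non-selective re-addition, or E1cB loss of the oxygen substituent, may outrun the SNAr closure. Enantiomeric purity would then be eroded or material diverted to a chalcone; incomplete facial control in the aldol event is the second concern. The fallback uses known chemistry and closes ring C at O1–C2 instead, so that no β-alkoxide ketone has to survive base. It sets out from compound 7. The fluorine is exchanged for hydroxyl by SNAr with the alkoxide of 2-(methylsulfonyl)ethanol (NaH, DMF, 0 → 25 °C), which fragments in the flask, to give 1-[2-hydroxy-4-(methoxymethoxy)-3-(3-methylbut-2-en-1-yl)phenyl]ethan-1-one F1. Double deprotonation and silylation (i-Pr2NLi, 2.2 equiv, then Me3SiCl, THF, −78 °C) give {1-[4-(methoxymethoxy)-3-(3-methylbut-2-en-1-yl)-2-(trimethylsilyloxy)phenyl]ethenyloxy}trimethylsilane F2. A Lewis-base-catalysed Mukaiyama aldol addition to aldehyde 12 follows (SiCl4, the binaphthyl-2,2′-diamine-derived bisphosphoramide catalyst of the antipode that delivers Re-face attack, CH2Cl2, −78 °C; aqueous KF/KH2PO4 work-up, which also removes both silyl groups). It should give (3R)-3-hydroxy-1-[2-hydroxy-4-(methoxymethoxy)-3-(3-methylbut-2-en-1-yl)phenyl]-3-[4-(methoxymethoxy)-3-(3-methylbut-2-en-1-yl)phenyl]propan-1-one F3. Mitsunobu cyclisation (PPh3, diisopropyl azodicarboxylate, THF, 0 °C) then closes ring C with inversion at the carbinol carbon and comes back to the route at compound 14.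

Step 2. The ortho-fluoro aryllithium may lose lithium fluoride (aryne formation) or suffer bromine migration before it is trapped, and the copper-mediated allylation may attack the tertiary terminus or give homocoupling. The fallback sets out from compound 2. The aryllithium (i-Pr2NLi, THF, −78 °C) is trapped at once with I2 to give 1-bromo-2-fluoro-3-iodo-4-(methoxymethoxy)benzene F4. The prenyl group is then introduced by Stille coupling at the more reactive C–I bond (tributyl(3-methylbut-2-en-1-yl)stannane, Pd(PPh3)4, DMF, 60 °C), so that carbon–carbon bond formation no longer depends on an organocopper allylation. The route is rejoined at compound 5.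

Step 8. Under protic acid the freed phenols may add to the neighbouring prenyl double bonds (chroman formation), and reversible opening of ring C may cost enantiomeric purity. The fallback sets out from compound 14 and replaces acetal solvolysis by a trans-protection. The two MOM acetals are exchanged for silyl ethers under aprotic, buffered conditions (Et3SiOTf, 2,2′-bipyridyl, CH2Cl2, 0 °C) to give (2S)-7-(triethylsilyloxy)-2-[3-(3-methylbut-2-en-1-yl)-4-(triethylsilyloxy)phenyl]-8-(3-methylbut-2-en-1-yl)-2,3-dihydro-4H-chromen-4-one F5. The silyl ethers are then cleaved with acetic acid-buffered n-Bu4NF (THF, 0 °C), which comes back to the route at compound 15.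

Further compounds
F1 | step 7 | 1-[2-hydroxy-4-(methoxymethoxy)-3-(3-methylbut-2-en-1-yl)phenyl]ethan-1-one | CC(=O)c1ccc(OCOC)c(CC=C(C)C)c1O
F2 | step 7 | {1-[4-(methoxymethoxy)-3-(3-methylbut-2-en-1-yl)-2-(trimethylsilyloxy)phenyl]ethenyloxy}trimethylsilane | C=C(O[Si](C)(C)C)c1ccc(OCOC)c(CC=C(C)C)c1O[Si](C)(C)C
F3 | step 7 | (3R)-3-hydroxy-1-[2-hydroxy-4-(methoxymethoxy)-3-(3-methylbut-2-en-1-yl)phenyl]-3-[4-(methoxymethoxy)-3-(3-methylbut-2-en-1-yl)phenyl]propan-1-one | CC(C)=CCc1cc([C@H](O)CC(=O)c2ccc(OCOC)c(CC=C(C)C)c2O)ccc1OCOC
F4 | step 2 | 1-bromo-2-fluoro-3-iodo-4-(methoxymethoxy)benzene | COCOc1ccc(Br)c(F)c1I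
F5 | step 8 | (2S)-7-(triethylsilyloxy)-2-[3-(3-methylbut-2-en-1-yl)-4-(triethylsilyloxy)phenyl]-8-(3-methylbut-2-en-1-yl)-2,3-dihydro-4H-chromen-4-one | CC(C)=CCc1cc([C@@H]2CC(=O)c3ccc(O[Si](CC)(CC)CC)c(CC=C(C)C)c3O2)ccc1O[Si](CC)(CC)CC
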